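Each hydroxyquinone ring (C1=O, C2–OH, C3–CH3, C4=O, C5 inter-ring, C6 arylethyl) is cut through its C2=C3 and C5=C6 bonds. The key step exploits that C3–C4–C5 of both rings, linked by the C5–C5' bond, form the chain of octane-3,6-dione, while C6–C1–C2 is a 2,3-dioxo ester. The dienediolate of the diketone, released from its bis(silyl enol ether), joins two molecules of the ketal-masked dioxo ester in a double aldol–Claisen [3+3] annulation: aldol condensation makes C5=C6, Claisen condensation makes C2=C3, and both rings appear at the quinone oxidation level without an oxidant.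

Key step: step 3

Remark: the target has no stereocentre and its SMILES defines no axial configuration, so the hindered ring–ring axis is left unassigned (racemic if rotation is slow); octane-3,6-dione is taken as a purchasable starting material.

Step 1
Reactants: 1 3-(2-methoxyphenyl)propanoic acid; 2 methyl 2,2-dimethoxyacetate
Product: 5 methyl 2,2-dimethoxy-5-(2-methoxyphenyl)-3-oxopentanoate, via acyl imidazolide 3 (not isolated), via lithium enolate 4 (not isolated)
Conditions: 1, CDI, THF, rt; added to 4 [from 2, LiN(iPr)2, THF, −78 °C] at −78 °C; aq. NH4Cl
Reagents that add atoms: none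
Why: C-acylation of an ester enolate by an acyl imidazolide (crossed Claisen-type acylation) should work because enolate 4 has a single nucleophilic carbon, 5 has no acidic hydrogen between its carbonyl groups, and the tetrahedral adduct that persists at −78 °C shields the new ketone from a second addition.

Step 2
Reactants: 6 octane-3,6-dione
Product: 7 (3Z,5Z)-3,6-bis(trimethylsilyloxy)octa-3,5-diene
Conditions: Me3SiCl, NaI, Et3N, MeCN, rt to 40 °C
Reagents that add atoms: chlorotrimethylsilane, C[Si](C)(C)Cl
Why: Soft enolisation with Me3SiI formed in situ and Et3N is an equilibrating silyl enol ether formation, and for this 1,4-diketone the conjugated diene with both enol ether double bonds pointing to the central CH2–CH2 unit should be the most stable bis-enol ether, with the Z,Z geometry that minimises allylic strain.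

Step 3
Reactants: 7 (3Z,5Z)-3,6-bis(trimethylsilyloxy)octa-3,5-diene; 5 methyl 2,2-dimethoxy-5-(2-methoxyphenyl)-3-oxopentanoate (two equivalents)
Product: 12 CNP0293637.0 (two 2-hydroxy-3-methyl-6-[2-(2-methoxyphenyl)ethyl]-1,4-benzoquinone rings joined C5–C5'), via dienediolate 8 (not isolated), via bis-aldol adduct 9 (not isolated), via bis-Dieckmann product 10 (not isolated), via bis(quinone monoketal) 11 (not isolated)
Conditions: MeLi (2 equiv), THF, 0 °C; 5 (2.2 equiv), −78 °C; LiN(SiMe3)2 (2.5 equiv), −78 °C to rt; 2 M HCl, THF, rt
Reagents that add atoms: water, O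
Why: Proposed new method: MeLi should cleave both silyl enol ethers of 7 to dienediolate 8, whose two internal carbons add at −78 °C to the ketone carbonyl of two molecules of 5 (aldol addition, making in each future ring the C5–C6 bond between the inter-ring carbon and the carbon that carries the arylethyl chain) to give 9; LiN(SiMe3)2 then deprotonates the CH2 of each ethyl ketone, which closes its ring by a Dieckmann-type Claisen condensation on the α,α-dimethoxy ester (making the C2–C3 bond between the future C–OH carbon and the methyl-bearing carbon) to give 10 as its diketonate, and aqueous acid dehydrates the two β-hydroxy ketones to 11 and hydrolyses both quinone monoketals to the hydroxyquinones of 12. The closest known reaction types are the Pechmann condensation of 1,2-diketones to p-benzoquinones (a double aldol [3+3] annulation) and the consecutive Michael–Claisen [3+3] annulation of ketones with acrylates to cyclohexane-1,3-diones; what is new is the pairing of a ketone α,α'-dinucleophile with a masked vicinal tricarbonyl, so that aldol plus Claisen deliver the ring directly at the hydroxyquinone oxidation level and the enolised β-diketone formed in the ring closure acts as the thermodynamic sink that also blocks retro-aldol cleavage. Each of the two rings closes by a 6-(enolendo)-exo-trig acyl substitution. The stereocentres of 9 and 10 form without control and are all erased by the dehydration, and the target has none. The selectivity needed is regiochemical (inter-ring carbon to the ketone of 5, methyl-bearing carbon to its ester, no attack at the central carbonyl) and is secured by the position of the enol ether double bonds in 7, by the ketone of 5 being more electrophilic than its ester at −78 °C, by the ethyl CH2 being the only unhindered α-position left in 9, and by the non-enolisable dimethyl ketal that masks the central carbonyl of 5.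

Compound list
1 | 3-(2-methoxyphenyl)propanoic acid | COc1ccccc1CCC(=O)O | starting material
2 | methyl 2,2-dimethoxyacetate | COC(=O)C(OC)OC | starting material
3 | 1-[3-(2-methoxyphenyl)propanoyl]-1H-imidazole (acyl imidazolide) | COc1ccccc1CCC(=O)n1ccnc1 | intermediate
4 | lithium 1,2,2-trimethoxyethen-1-olate (lithium enolate of 2) | [Li+].COC([O-])=C(OC)OC | intermediate
5 | methyl 2,2-dimethoxy-5-(2-methoxyphenyl)-3-oxopentanoate | COC(=O)C(OC)(OC)C(=O)CCc1ccccc1OC | intermediate
6 | octane-3,6-dione | CCC(=O)CCC(=O)CC | starting material
7 | (3Z,5Z)-3,6-bis(trimethylsilyloxy)octa-3,5-diene | CC/C(O[Si](C)(C)C)=C/C=C(\O[Si](C)(C)C)CC | intermediate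
8 | dilithium (3Z,5Z)-octa-3,5-diene-3,6-bis(olate) (dienediolate) | [Li+].[Li+].CC/C([O-])=C/C=C(\[O-])CC | intermediate
9 | dimethyl 3,6-dihydroxy-2,2,7,7-tetramethoxy-3,6-bis[2-(2-methoxyphenyl)ethyl]-4,5-di(propanoyl)octanedioate (bis-aldol adduct; mixture of diastereomers, stereocentres uncontrolled; present in the flask as its dilithium alkoxide) | COC(=O)C(OC)(OC)C(O)(CCc1ccccc1OC)C(C(=O)CC)C(C(=O)CC)C(O)(CCc1ccccc1OC)C(OC)(OC)C(=O)OC | intermediate
10 | bis-Dieckmann product: two 3,5-dihydroxy-4,4-dimethoxy-2-methyl-5-[2-(2-methoxyphenyl)ethyl]cyclohex-2-en-1-one rings joined C6–C6' (enol form of the cyclic 1,3-diketone; mixture of diastereomers; present in the flask as its lithium salt) | COc1ccccc1CCC1(O)C(C2C(=O)C(C)=C(O)C(OC)(OC)C2(O)CCc3ccccc3OC)C(=O)C(C)=C(O)C1(OC)OC | intermediate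
11 | bis(quinone monoketal): two 3-hydroxy-4,4-dimethoxy-2-methyl-5-[2-(2-methoxyphenyl)ethyl]cyclohexa-2,5-dien-1-one rings joined C6–C6' | COc1ccccc1CCC1=C(C2=C(CCc3ccccc3OC)C(OC)(OC)C(O)=C(C)C2=O)C(=O)C(C)=C(O)C1(OC)OC | intermediate
12 | CNP0293637.0: two 2-hydroxy-3-methyl-6-[2-(2-methoxyphenyl)ethyl]-1,4-benzoquinone rings joined C5–C5' (no stereocentre) | COc1ccccc1CCC1=C(C2=C(CCc3ccccc3OC)C(=O)C(O)=C(C)C2=O)C(=O)C(C)=C(O)C1=O | target

Total step count: 3
Longest linear sequence: 2 steps (step 1 then step 3, or step 2 then step 3)

Steps most likely to fail

1. Step 3 (Proposed new method). What may go wrong: proton transfer from the enolisable ketone 5 to dienediolate 8, and retro-aldol cleavage of 9 before the ring closures, would let the enolates equilibrate and erase the regiochemistry; the second addition next to the first may also be slowed by crowding. Fallback with known reactions, stepwise instead of one anionic cascade, setting out from 7 and 5 and coming back to the route at 10: the bonds to the ketones are made under Lewis-acid control, where no free enolate exists. A TiCl4-mediated double Mukaiyama aldol addition (CH2Cl2, −78 °C) should give bis-aldol adduct 9, now isolated. Its tertiary hydroxyls are capped with Me3SiOTf and 2,6-lutidine to give dimethyl 2,2,7,7-tetramethoxy-3,6-bis[2-(2-methoxyphenyl)ethyl]-4,5-di(propanoyl)-3,6-bis(trimethylsilyloxy)octanedioate F1, which can no longer undergo retro-aldol cleavage. LiN(SiMe3)2 in THF then effects the two Dieckmann-type ring closures to the silylated bis-Dieckmann product F2, and 2 M HCl in THF removes the silyl groups to return to 10, which under the same acid goes on through 11 to 12.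

2. Step 1. What may go wrong: self-condensation or loss of methoxide from enolate 4, enolisation of acyl imidazolide 3 by 4, and a second addition of 4 to the new ketone would all lower conversion to 5. Fallback setting out from 1 and coming back to the route at 5: the tricarbonyl is built first and masked afterwards. Coupling of 1 with methyl (triphenylphosphoranylidene)acetate (EDCI, DMAP, CH2Cl2) should give the acyl ylide methyl 5-(2-methoxyphenyl)-3-oxo-2-(triphenyl-λ5-phosphanylidene)pentanoate F3. Oxidative cleavage of the P=C bond with KHSO5 in aqueous THF gives the vicinal tricarbonyl as its hydrate, methyl 2,2-dihydroxy-5-(2-methoxyphenyl)-3-oxopentanoate F4. Trimethyl orthoformate in MeOH with catalytic TsOH converts the central gem-diol, the most electrophilic position, into the dimethyl ketal and returns to 5.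

3. Step 2. What may go wrong: acid-promoted cyclodehydration of the 1,4-diketone to a furan, and incomplete equilibration that leaves non-conjugated enol ether regioisomers. Fallback setting out from 6 and coming back to the route at 7: the furan is made on purpose and used to fix the regiochemistry. TsOH in refluxing toluene with removal of water gives 2,5-diethylfuran F5 by Paal–Knorr cyclisation. Oxidative ring opening with mCPBA (CH2Cl2, 0 °C) gives (Z)-oct-4-ene-3,6-dione F6. Reductive 1,4-bis-silylation with Zn dust and Me3SiCl in THF then delivers 7, with the enol ether double bonds placed by the former C=C bond; any geometric isomer of 7 leads to the same dienediolate connectivity.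

Further compounds
F1 | step 3 | dimethyl 2,2,7,7-tetramethoxy-3,6-bis[2-(2-methoxyphenyl)ethyl]-4,5-di(propanoyl)-3,6-bis(trimethylsilyloxy)octanedioate (bis(trimethylsilyl ether) of 9, mixture of diastereomers) | COC(=O)C(OC)(OC)C(O[Si](C)(C)C)(CCc1ccccc1OC)C(C(=O)CC)C(C(=O)CC)C(O[Si](C)(C)C)(CCc1ccccc1OC)C(OC)(OC)C(=O)OC
F2 | step 3 | silylated bis-Dieckmann product: two 3-hydroxy-4,4-dimethoxy-2-methyl-5-[2-(2-methoxyphenyl)ethyl]-5-(trimethylsilyloxy)cyclohex-2-en-1-one rings joined C6–C6' (mixture of diastereomers) | COc1ccccc1CCC1(O[Si](C)(C)C)C(C2C(=O)C(C)=C(O)C(OC)(OC)C2(O[Si](C)(C)C)CCc3ccccc3OC)C(=O)C(C)=C(O)C1(OC)OC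
F3 | step 1 | methyl 5-(2-methoxyphenyl)-3-oxo-2-(triphenyl-λ5-phosphanylidene)pentanoate | COC(=O)C(C(=O)CCc1ccccc1OC)=P(c1ccccc1)(c1ccccc1)c1ccccc1
F4 | step 1 | methyl 2,2-dihydroxy-5-(2-methoxyphenyl)-3-oxopentanoate | COC(=O)C(O)(O)C(=O)CCc1ccccc1OC
F5 | step 2 | 2,5-diethylfuran | CCc1ccc(CC)o1
F6 | step 2 | (Z)-oct-4-ene-3,6-dione | CCC(=O)/C=C\C(=O)CC
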